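I commit this flask to one number read from the two earlier runs.

common to all: L 0.085 M

| charge | G | remark | time | volume of the second phase over the first |
|---|---|---|---|---|
| autumn | 0.60 equiv | run made earlier |  |  |
| noon | 1.4 equiv | run made earlier |  |  |
| flask | 0.900 equiv |  | 15 h | 0.25 |

- autumn (time / h: D / %): 1.00: 2.4; 1.33: 3.5; 2.00: 4.4; 3.00: 5.8; 5.00: 6.2; 8.00: 2.1; 12.0: 5.0
- noon (time / h: D / %): 0.667: 4.8; 2.00: 9.8; 3.00: 10.3; 5.00: 13.2; 8.00: 13.1; 10.0: 12.0; 12.0: 11.6

(standard deviation of a reading: 1 percentage point)

1. the D standing at 15 h, as a percentage of the L charged
2. the change that raises the amount of D at 15 h, in percent of the L charged most ("none" if none brings more than 2 percentage points) (north-west / north / none)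
3. amount of D at 15 h, in percent of the L charged, after north-west

- north-west: doubling the amount of G, all else as stated
- north: doubling the transfer coefficient of G, all else as stated

- in the second phase: G; everything else is in the first
- charges count per volume of the first phase; a concentration in a rate is the amount of a species over the volume of its own phase; every rate counts per litre of the first phase
- the earlier runs hold the two phases in the same ratio of volumes as the flask asked about

In this flask G is charged in the smaller amount (0.900 equiv), so I write its balance: what was charged equals what stands as D plus whatever else holds it, and the readings show the first term. From 5.00 h on, setting aside the 2.1 % at 8.00 h, which lies below both its neighbours, the autumn run gives 9.33 % of its G standing as D and the noon run 8.91 %. Together they give 8.99 %, the plateau share, D standing on the level over the G charged.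

Now the settings, by hand. For the amount of G, the share gives 8.09 % in this flask and 16.2 % with G doubled, a gain beyond the 2 percentage points line. For time, 15 h lies later than the 5.00 h at which the noon run stood level, so I hold the number. For transfer, the same comparison tells me that faster transfer brings the level sooner, and I expect no gain from it.

The forecast says 8.3 %, chooses north-west and gives 15.4 % after it, reading the level thus: “this looks like a reversible L + G ⇌ D equilibrium rather than exhaustion”. My 8.09 % stands lower than its 8.3 %.

The flask gives 7.60 % and the better change is north-west: doubling G gives 16.0 %, a gain of 8.4 points, and doubling transfer gives 0 points. The share comes to 8.44 % and 8.89 %.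

    Z ⇌ G, rate k1*([Z] - [G]/K1) per volume of the first phase (partition coefficient = 3.00, kL = 6.10 /h)
    L + Z → D (k = 1.60 /M/h)
    L + D → X (k = 7.70 /M/h)
    2 L → J (k = 0.710 /M/h)

At 15.0 h this flask makes D at 0.923 of the rate at which it uses D up, a quasi-steady state, and 30.9 % of the L charged has passed through the making of D, against 7.60 % standing. For the forecast to be wrong a run has to show the share moved: with the rate constant of that making doubled, this flask stands at 12.9 % at 15 h, against the 8.3 % of the forecast.

For the neighbour with 0.021 M of L at the same equivalents, the share gives 8.09 % again; that flask computes to 7.72 %, with 50 % of its L still there.

Readings and results were computed from invented constants, and the scatter is random.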